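**Synthesis proposal for CNP0555433.1 (compound 20): Birch dearomatisation of a spiro-fused 5-methoxyisochromanone**

## Analysis of the target

The target 20 is a 6,7-seco-ent-kauranoid, and ent-kaurane numbering is used throughout: ring A is C1–C5/C10 with the C18 methyl and the C19 oxymethylene on C4, C6 is the γ-lactone carbonyl on C5, C20 is the oxymethylene on C10, C7 is the δ-lactone carbonyl on C8, ring C is C8/C9/C11–C14, C15(=O)–C16 is the two-carbon bridge and C17 is the CH2OH on C16. Four rings are present: cyclohexane A cis-fused to the γ-lactone (C6–O–C19), a δ-lactone (C7–O–C20) that is spiro at C10 and cis-fused to ring C across C8–C9, and a bicyclo[3.2.1]octane made of ring C and the C15–C16 bridge. There are eight stereocentres, three of them quaternary (C4, C10, C8), and C10–C9–C8 form a contiguous triad. On ring A the three oxygenated one-carbon branches C19, C6 and C20 lie on one face (α) and C18, H-5 and C9 on the other (β); across the δ-lactone H-9 and C15 are syn; the C11 hydroxyl is equatorial, cis to C10 and anti to the bridge; at C16 the CH2OH points endo (towards C11/C12) and H-16 exo (towards C14). The sensitive groups are the non-enolisable β-keto lactone at C8 (retro-Claisen), the β-hydroxy ketone C17–C16–C15 (dehydration to the exo-methylene enone, epimerisation at C16), the epimerisable C5, and the two lactones, which could exchange alcohol partners. The difficulty is that no ring B relays stereochemistry: the two arms of the spiro centre (C1 and C5) must be matched with C9 and C8 across a single bond. The feature that invites the chosen move is ring C itself: C8 carries the carboxyl carbon C7, C9 carries the spiro carbon C10 and C11 carries oxygen on three contiguous ring atoms, which is the pattern of a 2-alkyl-3-methoxybenzoate and, with O–C20–C10, of a 5-methoxyisochroman-1-one spiro-fused at C10. Ring C and the δ-lactone can therefore be carried as a flat arene and dearomatised by Birch reduction, which turns C11 into the carbonyl, leaves the double bond at C12=C13 where ring D must close and leaves C8 enolisable. Ring A with C6 on C5, C18/C19 on C4 and C20 on C10 is the skeleton of α-cyclogeranic acid.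

## Retrosynthetic reasoning

**C11–O–Si and the C17–O / C16–H pair (20 ⇐ 19 ⇐ 17).** The β-hydroxy ketone is the most fragile part and is made last. Removing the silyl ether gives 19. The C17 hydroxyl and H-16 are then taken back to the exo-methylene enone 17 by a formal anti-Markovnikov hydration (conjugate borylation, protonation, oxidation). This places C16 under kinetic control from the open exo face and avoids strong base.

**C15=O (17 ⇐ 16 ⇐ 15).** The ketone is cut back to the allylic methylene of 15. C15 is the only allylic CH2 of the exocyclic alkene, so allylic oxidation is unambiguous.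

**C13–C16, ring D (15 ⇐ 14).** The bridge is opened at C13–C16. Forward, a C16 vinyl radical held on the β face of C8 closes 5-exo on C13 of a C12=C13 double bond, so C13 needs no separate control.

**C8–C15, the quaternary centre (14 ⇐ 12 + 13).** The three-carbon unit is removed from C8, which leaves a lactone with an acidic C8–H and the allylic bromide 13. The cut is made here, and not in the dearomatisation flask, because only with C9 already sp3 do H-9, C10 and the C11 oxygen steer the electrophile to the correct face.

**C11 carbinol (12 ⇐ 11 ⇐ 10).** The protected 11α-alcohol goes back to the enone 10. The reduction must be done before ring D exists, because in the bicycle the bridge blocks the face from which hydride has to come.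

**Ring C from an arene, the key disconnection (10 ⇐ 9 ⇐ 8).** Ring C of 10 is re-aromatised to the anisole of 8. What is gained is that everything chiral in 8 sits in ring A, and the ring C/δ-lactone half becomes an achiral commercial benzoic acid. Forward, Birch reduction has to reduce the benzoate ring at C8 and C12, and hydrolysis of 9 has to give the C11 ketone, the C12=C13 bond and the right C9 epimer.

**C9–C10, the spiro centre (8 ⇐ 7 ⇐ 6 ⇐ 4 + 5).** The aryl–C10 bond is cut with the ester tether kept. Forward this is a 6-exo Heck cyclisation of the aryl iodide 6 onto the C10=C1 double bond, followed by hydrogenation of the transposed alkene in 7. Ester 6 comes from allylic alcohol 4 and acid 5.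

**C20–O and C19–O on a terpenoid acid (4 ⇐ 3 ⇐ 2 ⇐ 1).** Alcohol 4 differs from lactone 3 by allylic oxidation of the vinylic methyl C20. Lactone 3 differs from acid 2 by one C–H lactonisation of the gem-dimethyl group, which creates the quaternary C4 from the C5 stereocentre. Acid 2 is one enantiomer of the commercial racemate 1.

## Alternatives that were turned down

Alternative 1: Ester-tethered intramolecular Diels–Alder reaction, the textbook route. The cut is C8–C9 plus C13–C14: triene ester A1 (a 2-silyloxydiene on C9 of an already quaternary C10, and a 2-(2-bromoallyl)acrylate on O–C20) would be heated to give A2, with δ-lactone and ring C formed together, followed by radical closure of ring D.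
- The precursor already holds the quaternary C10 with two different branches next to the epimerisable lactone; building it by enolate chemistry at C10 in the presence of the acidic C5–H would cost about as many steps as the whole first half of the chosen route.
- The cycloaddition joins a 1,1-disubstituted dienophile carbon to a diene terminus on a neopentyl carbon through an s-trans ester, so it needs high temperature, which a silyl dienol ether tolerates poorly.
- One transition state would have to deliver endo/exo and π-facial selectivity at once.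
- It is the route most chemists would draw first.

Alternative 2: Birch reductive alkylation in one pot. Same arene, but the lactone enolate from 8 is trapped directly with 13, so that dearomatisation and the quaternary C8 come together (expected product A3).
- In that enolate C9 is still sp2. The faces of C8 are then told apart only by the two arms of the spiro centre, which straddle the ring plane to avoid the C11 methoxy group.
- The branched arm C5 shields its own face, so the bromide should enter syn to the CH2 arm C1. That is the C8 epimer A3, and a quaternary centre cannot be corrected later.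
- The step saved is not worth a probable wrong diastereomer.

Alternative 3: Desymmetrising radical cyclisation onto a Birch diene. The cut is C9–C10 on a prochiral ring: ester A4 (alcohol 4 acylated with the reductive-alkylation product of benzoic acid and 13) would give a tertiary C10 radical by hydrogen-atom transfer to C10=C1, which closes 6-exo on one of the two diastereotopic ring alkenes with oxygen trapping at C11.
- A nucleophilic tertiary radical and an unactivated 1,2-disubstituted alkene are polarity-mismatched.
- The 6-exo closure must pass through the disfavoured s-cis ester rotamer and is slow.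
- The doubly allylic C12–H bonds and the vinyl bromide compete for hydrogen-atom transfer.
- The C11 oxygen would arrive without stereocontrol; the polarity-matched dienone variant puts the oxygen on C12 instead.

Key step: step 7

Remarks before the steps:
- Descriptors α/β refer to the usual ent-kaurane drawing: C19, C6, C20 and the C11 oxygen are α; C18, H-5, H-9 and the C15–C16 bridge are β.
- The 1-phenylethylamine enantiomer in step 1 is the one that gives the less soluble salt with the (R)-acid.
- Assumption: C8 in 9–12 and C15 in 16 are inconsequential stereocentres (removed in steps 10 and 13). Compounds 9 and 16 are written without a descriptor there, and 10–12 as the trans-fused C8 epimer (8α-H).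

## Route

Step 1
Reactants: 1 rac-α-cyclogeranic acid
Product: 2 (R)-α-cyclogeranic acid
Conditions: 1-phenylethylamine (0.6 equiv, enantiomer chosen for the (R)-acid), acetone, recrystallise the salt; then 1 M HCl, Et2O
Reagents that add atoms: none
Why: Classical resolution through diastereomeric ammonium salts; C5 is the only stereocentre and no base strong enough to deconjugate the β,γ-unsaturated acid is present.

Step 2
Reactants: 2 (R)-α-cyclogeranic acid
Product: 3 cis-fused 6,19-lactone (3aR,7aS)-3a,7-dimethyl-3a,4,5,7a-tetrahydro-2-benzofuran-1(3H)-one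
Conditions: Pd(OAc)2 (10 mol %), N-acetyl-β-alanine (20 mol %), t-BuOOH (2 equiv), NaOAc, HFIP, 60 °C
Reagents that add atoms: none
Why: Pd(II)-catalysed carboxylate-directed γ-C(sp3)–H lactonisation (cyclopalladation of a methyl group on the β-quaternary carbon, oxidation, C–O reductive elimination); the carboxyl on C5 is pseudo-axial (A1,2 strain with the C20 methyl), so only the cis methyl is gauche to it and becomes C19, which transfers the C5 configuration to the new quaternary centre C4.

Step 3
Reactants: 3 cis-fused 6,19-lactone
Product: 4 allylic alcohol (3aR,7aR)-7-(hydroxymethyl)-3a-methyl-3a,4,5,7a-tetrahydro-2-benzofuran-1(3H)-one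
Conditions: SeO2 (0.5 equiv), t-BuOOH (3 equiv), CH2Cl2, rt; then NaBH4, MeOH, 0 °C
Reagents that add atoms: tert-butyl hydroperoxide CC(C)(C)OO (terminal oxidant, oxygen delivered through selenium dioxide O=[Se]=O)
Why: Selenium dioxide allylic oxidation (ene reaction, then [2,3]-shift) goes to the allylic position on the more substituted alkene carbon C10, where the methyl C20 reacts in preference to the tertiary, carbonyl-deactivated C5–H; borohydride returns any over-oxidised enal to 4 without touching the lactone.

Step 4
Reactants: 4 allylic alcohol; 5 2-iodo-3-methoxybenzoic acid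
Product: 6 [(3aR,7aR)-3a-methyl-1-oxo-1,3,3a,4,5,7a-hexahydro-2-benzofuran-7-yl]methyl 2-iodo-3-methoxybenzoate
Conditions: DCC, DMAP (cat.), CH2Cl2, 0 °C to rt
Reagents that add atoms: none
Why: Steglich esterification of a primary allylic alcohol with a hindered benzoic acid under neutral conditions that leave the lactone and C5 alone.

Step 5
Reactants: 6 aryl iodide ester
Product: 7 spiro Heck product 11-methoxy-6,7-seco-ent-podocarpa-1,8,11,13-tetraene-6,19:7,20-diolide
Conditions: Pd(OAc)2 (10 mol %), PPh3 (20 mol %), Et3N (2 equiv), MeCN, 80 °C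
Reagents that add atoms: none
Why: Intramolecular Mizoroki–Heck reaction: oxidative addition, 6-exo-trig syn-carbopalladation of C10=C1 that creates the quaternary spiro centre C10, then β-hydride elimination towards C2; the arylpalladium adds to the face away from C6 and C19 (the convex face of the cis-fused lactone), which puts C9 on the β face and C20 axial next to C19 as in the target.

Step 6
Reactants: 7 spiro Heck product
Product: 8 aryl bis-lactone 11-methoxy-6,7-seco-ent-podocarpa-8,11,13-triene-6,19:7,20-diolide
Conditions: H2 (1 atm), 10 % Pd/C, EtOAc, rt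
Reagents that add atoms: none
Why: Heterogeneous hydrogenation of the isolated ring alkene; the anisole, both lactones and the benzylic quaternary centre are inert, no stereocentre forms, and any double-bond isomer from step 5 converges on 8.

Step 7
Reactants: 8 aryl bis-lactone
Product: 10 11-oxo-6,7-seco-ent-podocarp-12-ene-6,19:7,20-diolide, via dihydroarene enol ether 9 (not isolated)
Conditions: Li (2.5 equiv), NH3(l)/THF, t-BuOH (1.5 equiv), −78 °C; NH4Cl; then 1 M HCl, THF, 40 °C
Reagents that add atoms: water O
Why: Birch reduction: electron transfer to the aryl ester, protonation at C12 (para to the ester-bearing C8) by t-BuOH, a second electron transfer to the lactone enolate and protonation at C8 on quench give 9, with the methoxy group and the alkyl branch C10 on the remaining double bonds as the Birch rule requires. Aqueous acid then hydrolyses the enol ether (C11 becomes the ketone, C9 becomes sp3) and moves C13=C14 into conjugation as C12=C13. The closest known reaction type is the Birch reduction of 3-methoxybenzoic acid derivatives and alkyl benzoates followed by enol ether hydrolysis to cyclohexenones. No ring is closed: the flat ring of 8 becomes ring C with the C11 oxygen, the C12=C13 bond needed for ring D and an enolisable C8–H for the later quaternisation. The new stereocentre C9 is α to the ketone and equilibrates under the acid, controlled by the spiro centre C10: only in the wanted epimer can the δ-lactone chair hold C11 and the branched arm C5 both equatorial, with just the CH2 arm C1 axial. C8 is formed as H-epimers that do not matter, because it is planarised in step 10. The step needs reduction of the benzoate ring before the aliphatic lactone, which the far better electron-acceptor ability of the aryl ester and the limited metal at −78 °C should secure, and ketone-directed rather than lactone-directed double-bond migration, which the faster enolisation of the ketone should secure.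

Step 8
Reactants: 10 enone bis-lactone
Product: 11 11α-hydroxy-6,7-seco-ent-podocarp-12-ene-6,19:7,20-diolide
Conditions: (S)-Me-CBS oxazaborolidine (0.3 equiv), catecholborane (1.5 equiv), toluene, −78 °C
Reagents that add atoms: none
Why: Corey–Bakshi–Shibata reduction, 1,2-selective on the enone; the catalyst binds the carbonyl on the side of the vinyl carbon C12 (small) and away from the tertiary C9 bearing the spiro centre (large), so the (S)-catalyst delivers hydride to the β face and gives the 11α-alcohol, the face the substrate also prefers (anti to C10).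

Step 9
Reactants: 11 11α-allylic alcohol
Product: 12 11α-(tert-butyldimethylsilyloxy)-6,7-seco-ent-podocarp-12-ene-6,19:7,20-diolide
Conditions: TBSOTf, 2,6-lutidine, CH2Cl2, −78 to 0 °C
Reagents that add atoms: tert-butyldimethylsilyl triflate CC(C)(C)[Si](C)(C)OS(=O)(=O)C(F)(F)F
Why: Silylation of the secondary allylic alcohol, so that only C8–H is acidic in step 10 and the C11 oxygen survives the oxidations at C15.

Step 10
Reactants: 12 silyl ether; 13 2,3-dibromopropene
Product: 14 8-(2-bromoprop-2-enyl) derivative of 12 (new group on the β face, syn to H-9)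
Conditions: LDA (1.2 equiv), THF, −78 °C; then 13, DMPU, −78 to −30 °C
Reagents that add atoms: none
Why: Alkylation of the δ-lactone enolate with an allylic bromide (C8–H is far more accessible than C5–H, which lies between two quaternary carbons); the electrophile enters the ring-fusion enolate syn to H-9, anti to the vicinal C9–C10 bond, to the C11 silyl ether and to the axial CH2 arm C1 of the spiro centre, which sets the quaternary C8 and the cis ring fusion.

Step 11
Reactants: 14 vinyl bromide
Product: 15 11α-(tert-butyldimethylsilyloxy)-6,7-seco-ent-kaur-16-ene-6,19:7,20-diolide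
Conditions: Bu3SnH (1.5 equiv), AIBN (0.2 equiv), benzene, 80 °C, 0.02 M
Reagents that add atoms: none
Why: Stannane-mediated radical cyclisation: the C16 vinyl radical adds 5-exo-trig to C13 and the C12 radical is reduced; the tether on the β face of C8 can reach C13 only from that face, so C13 and the bicyclo[3.2.1]octane with its exocyclic methylene follow from C8.

Step 12
Reactants: 15 exo-methylene bicycle
Product: 16 15-hydroxy derivative of 15 (allylic alcohol, C15 configuration not needed)
Conditions: SeO2 (0.5 equiv), t-BuOOH (3 equiv), CH2Cl2, rt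
Reagents that add atoms: tert-butyl hydroperoxide CC(C)(C)OO (terminal oxidant, oxygen delivered through selenium dioxide O=[Se]=O)
Why: Selenium dioxide allylic hydroxylation; C15 is the only allylic methylene, because the other allylic position C13 is a bridgehead whose ene reaction would need an anti-Bredt alkene.

Step 13
Reactants: 16 allylic alcohol
Product: 17 11α-(tert-butyldimethylsilyloxy)-15-oxo-6,7-seco-ent-kaur-16-ene-6,19:7,20-diolide
Conditions: Dess–Martin periodinane, CH2Cl2, rt
Reagents that add atoms: none
Why: Dess–Martin oxidation of the secondary allylic alcohol to the α-methylene cyclopentanone under neutral conditions that the non-enolisable β-keto lactone tolerates.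

Step 14
Reactants: 17 exo-methylene enone
Product: 19 17-hydroxy-11α-(tert-butyldimethylsilyloxy)-15-oxo-6,7-seco-ent-kaurane-6,19:7,20-diolide, via C17 pinacolboronate 18 (not isolated)
Conditions: CuCl (10 mol %), Xantphos (10 mol %), NaOt-Bu (10 mol %), B2pin2 (1.1 equiv), MeOH (2 equiv), THF, 0 °C to rt; then NaBO3·4H2O, THF/H2O, 0 °C
Reagents that add atoms: bis(pinacolato)diboron CC1(C)OB(OC1(C)C)B1OC(C)(C)C(C)(C)O1 (boron of 18); sodium perborate [Na+].[Na+].O[B-]1(O)OO[B-](O)(O)OO1 (oxygen at C17)
Why: Copper(I)-catalysed conjugate borylation of the enone puts boron on C17, methanol protonates the copper enolate at C16 from the exo face (the side of the one-carbon bridge C14), and perborate oxidises the C–B bond with retention; this formal anti-Markovnikov hydration sets C16 with H exo and CH2OH endo.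

Step 15
Reactants: 19 silyl ether of the target
Product: 20 target, 11α,17-dihydroxy-15-oxo-6,7-seco-ent-kaurane-6,19:7,20-diolide (CNP0555433.1)
Conditions: HF·pyridine, THF/pyridine, 0 °C to rt
Reagents that add atoms: none
Why: Acidic fluoride cleaves the silyl ether without the base that would epimerise C16, eliminate water from the β-hydroxy ketone or open the β-keto lactone.

## Compound list

1 | rac-α-cyclogeranic acid (rac-2,6,6-trimethylcyclohex-2-ene-1-carboxylic acid) | CC1=CCCC(C)(C)C1C(=O)O | starting material
2 | (R)-α-cyclogeranic acid | CC1=CCCC(C)(C)[C@H]1C(=O)O | intermediate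
3 | (3aR,7aS)-3a,7-dimethyl-3a,4,5,7a-tetrahydro-2-benzofuran-1(3H)-one (cis-fused; C6 carbonyl, O on C19) | C[C@@]12CCC=C(C)[C@@H]1C(=O)OC2 | intermediate
4 | (3aR,7aR)-7-(hydroxymethyl)-3a-methyl-3a,4,5,7a-tetrahydro-2-benzofuran-1(3H)-one | C[C@@]12CCC=C(CO)[C@@H]1C(=O)OC2 | intermediate
5 | 2-iodo-3-methoxybenzoic acid | COc1cccc(C(=O)O)c1I | starting material
6 | [(3aR,7aR)-3a-methyl-1-oxo-1,3,3a,4,5,7a-hexahydro-2-benzofuran-7-yl]methyl 2-iodo-3-methoxybenzoate | C[C@@]12CCC=C(COC(=O)c3cccc(OC)c3I)[C@@H]1C(=O)OC2 | intermediate
7 | 11-methoxy-6,7-seco-ent-podocarpa-1,8,11,13-tetraene-6,19:7,20-diolide (spiro at C10, aryl carbon C9 β, C20 α) | C[C@@]12CC=C[C@]3(COC(=O)c4cccc(OC)c43)[C@@H]1C(=O)OC2 | intermediate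
8 | 11-methoxy-6,7-seco-ent-podocarpa-8,11,13-triene-6,19:7,20-diolide | C[C@@]12CCC[C@]3(COC(=O)c4cccc(OC)c43)[C@@H]1C(=O)OC2 | intermediate
9 | 11-methoxy-6,7-seco-ent-podocarpa-9(11),13-diene-6,19:7,20-diolide (C8 epimers, not isolated) | C[C@@]12CCC[C@]3(COC(=O)C4C=CCC(OC)=C43)[C@@H]1C(=O)OC2 | intermediate
10 | 11-oxo-6,7-seco-ent-podocarp-12-ene-6,19:7,20-diolide (9β-H; written as 8α-H) | C[C@@]12CCC[C@]3(COC(=O)[C@@H]4CC=CC(=O)[C@H]43)[C@@H]1C(=O)OC2 | intermediate
11 | 11α-hydroxy-6,7-seco-ent-podocarp-12-ene-6,19:7,20-diolide | C[C@@]12CCC[C@]3(COC(=O)[C@@H]4CC=C[C@@H](O)[C@H]43)[C@@H]1C(=O)OC2 | intermediate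
12 | 11α-(tert-butyldimethylsilyloxy)-6,7-seco-ent-podocarp-12-ene-6,19:7,20-diolide | C[C@@]12CCC[C@]3(COC(=O)[C@@H]4CC=C[C@@H](O[Si](C)(C)C(C)(C)C)[C@H]43)[C@@H]1C(=O)OC2 | intermediate
13 | 2,3-dibromopropene | C=C(Br)CBr | starting material
14 | 8-(2-bromoprop-2-enyl)-11α-(tert-butyldimethylsilyloxy)-6,7-seco-ent-podocarp-12-ene-6,19:7,20-diolide (bromoallyl β, syn to H-9) | C[C@@]12CCC[C@]3(COC(=O)[C@@]4(CC(Br)=C)CC=C[C@@H](O[Si](C)(C)C(C)(C)C)[C@H]43)[C@@H]1C(=O)OC2 | intermediate
15 | 11α-(tert-butyldimethylsilyloxy)-6,7-seco-ent-kaur-16-ene-6,19:7,20-diolide | C[C@@]12CCC[C@]3(COC(=O)[C@@]45C[C@@H](C[C@@H](O[Si](C)(C)C(C)(C)C)[C@H]43)C(=C)C5)[C@@H]1C(=O)OC2 | intermediate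
16 | 15-hydroxy-11α-(tert-butyldimethylsilyloxy)-6,7-seco-ent-kaur-16-ene-6,19:7,20-diolide (C15 not defined) | C[C@@]12CCC[C@]3(COC(=O)[C@@]45C[C@@H](C[C@@H](O[Si](C)(C)C(C)(C)C)[C@H]43)C(=C)C5O)[C@@H]1C(=O)OC2 | intermediate
17 | 11α-(tert-butyldimethylsilyloxy)-15-oxo-6,7-seco-ent-kaur-16-ene-6,19:7,20-diolide | C[C@@]12CCC[C@]3(COC(=O)[C@@]45C[C@@H](C[C@@H](O[Si](C)(C)C(C)(C)C)[C@H]43)C(=C)C5=O)[C@@H]1C(=O)OC2 | intermediate
18 | 17-(4,4,5,5-tetramethyl-1,3,2-dioxaborolan-2-yl)-11α-(tert-butyldimethylsilyloxy)-15-oxo-6,7-seco-ent-kaurane-6,19:7,20-diolide (H-16 exo, not isolated) | C[C@@]12CCC[C@]3(COC(=O)[C@@]45C[C@@H](C[C@@H](O[Si](C)(C)C(C)(C)C)[C@H]43)[C@@H](CB6OC(C)(C)C(C)(C)O6)C5=O)[C@@H]1C(=O)OC2 | intermediate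
19 | 17-hydroxy-11α-(tert-butyldimethylsilyloxy)-15-oxo-6,7-seco-ent-kaurane-6,19:7,20-diolide | C[C@@]12CCC[C@]3(COC(=O)[C@@]45C[C@@H](C[C@@H](O[Si](C)(C)C(C)(C)C)[C@H]43)[C@@H](CO)C5=O)[C@@H]1C(=O)OC2 | intermediate
20 | 11α,17-dihydroxy-15-oxo-6,7-seco-ent-kaurane-6,19:7,20-diolide (CNP0555433.1) | C[C@@]12CCC[C@]3(COC(=O)[C@@]45C[C@@H](C[C@@H](O)[C@H]43)[C@@H](CO)C5=O)[C@@H]1C(=O)OC2 | target

## Step count and least certain steps

Total step count: 15. Longest linear sequence: 15 steps (1 to 20); 5 and 13 enter as commercial building blocks.

**Step 7 (key step).** The dissolving metal may also reduce or ammonolyse the aliphatic γ-lactone, and thermodynamic control at C9 may be incomplete. Fallback from 8, back at 10, without dissolving metal: demethylation with BBr3 (CH2Cl2, −78 to −20 °C) gives the phenol F1. Palladium-catalysed partial hydrogenation of the phenol (Pd/C, H2, CH2Cl2) gives the saturated 11-ketone F2, with C9 again equilibrating next to the ketone. IBX dehydrogenation at the less hindered C12–C13 (DMSO, 70 °C) then gives 10.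

**Step 2.** Palladium(II) and peroxide may oxidise the ring alkene or the allylic C20–H instead of the methyl group, and the β,γ-unsaturated acid may deconjugate with loss of the C5 information. Fallback from 2, back at 8, which moves the C–H lactonisation to an alkene-free stage:
- benzylation (BnBr, K2CO3, DMF) gives benzyl (R)-α-cyclogeranate F3;
- selenium dioxide oxidation as in step 3 gives the allylic alcohol F4;
- DCC coupling with 5 gives the aryl iodide ester F5;
- Heck cyclisation as in step 5 gives the spiro ester F6 (aryl anti to the pseudo-axial ester on C5);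
- hydrogenation over Pd/C saturates the alkene and removes the benzyl group to give the acid F7;
- the same Pd-catalysed γ-C–H lactonisation of F7, now without an alkene, gives 8.

**Step 5.** Palladium(0) may ionise the allylic benzoate to a π-allyl complex instead of adding to the aryl iodide, and hydride re-addition may scramble the alkene. Fallback from 6, back at 8: aryl radical cyclisation (Bu3SnH, AIBN, slow addition, benzene, 80 °C) closes the same bond 6-exo and reduces the C1 radical, so 8 forms directly and step 6 is not needed.

**Step 8.** Catalyst and substrate may be mismatched if the vinyl side, not the C9 side, acts as the large group, giving poor facial selectivity at C11. Fallback from 10, back at 11: Luche reduction (NaBH4, CeCl3, MeOH, −78 °C) gives the substrate-controlled alcohol. If it is the 11β-alcohol F8, Mitsunobu inversion (4-nitrobenzoic acid, PPh3, DIAD) gives the 11α-(4-nitrobenzoate) F9, and brief methanolysis (K2CO3 cat., MeOH, 0 °C) gives 11.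

**Step 11.** The C16 vinyl radical may abstract the syn-axial, allylic and oxygen-activated H-11 (1,5-hydrogen transfer) in competition with the 5-exo closure, or rearrange to the 6-endo product at low stannane concentration. Fallback from 14, back at 15, which removes H-11 before the cyclisation:
- HF·pyridine gives the allylic alcohol F10;
- MnO2 gives the enone F11;
- the same stannane cyclisation, now onto the enone β-carbon, gives the bicyclic 11-ketone F12;
- SmI2 in THF/MeOH reduces the ketone under thermodynamic control to the equatorial 11α-alcohol F13 (hydride reagents would attack from the open α side and give the axial epimer);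
- TBSOTf/2,6-lutidine gives 15.

**Step 14.** Protonation at C16 may lose its exo selectivity through enolate equilibration under the basic borylation and perborate conditions, and alkoxide may open the β-keto lactone. Fallback from 16, back at 20, which sets C16 by syn addition before the ketone exists:
- hydroboration of the exocyclic alkene from the exo face (9-BBN, THF; NaBO3) gives the 15,17-diol F14;
- TBSCl/imidazole silylates the primary alcohol to give F15;
- Dess–Martin oxidation gives the 15-ketone F16;
- HF·pyridine removes both silyl groups to give 20.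

## Further compounds

F1 | step 7 | 11-hydroxy-6,7-seco-ent-podocarpa-8,11,13-triene-6,19:7,20-diolide (phenol) | C[C@@]12CCC[C@]3(COC(=O)c4cccc(O)c43)[C@@H]1C(=O)OC2
F2 | step 7 | 11-oxo-6,7-seco-ent-podocarpane-6,19:7,20-diolide | C[C@@]12CCC[C@]3(COC(=O)[C@@H]4CCCC(=O)[C@H]43)[C@@H]1C(=O)OC2
F3 | step 2 | benzyl (R)-α-cyclogeranate | CC1=CCCC(C)(C)[C@H]1C(=O)OCc1ccccc1
F4 | step 2 | benzyl (1R)-2-(hydroxymethyl)-6,6-dimethylcyclohex-2-ene-1-carboxylate | OCC1=CCCC(C)(C)[C@H]1C(=O)OCc1ccccc1
F5 | step 2 | [(6R)-6-(benzyloxycarbonyl)-5,5-dimethylcyclohex-1-en-1-yl]methyl 2-iodo-3-methoxybenzoate | COc1cccc(C(=O)OCC2=CCCC(C)(C)[C@H]2C(=O)OCc2ccccc2)c1I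
F6 | step 2 | benzyl 11-methoxy-7-oxo-6,7-seco-ent-podocarpa-1,8,11,13-tetraen-7,20-olid-6-oate (spiro Heck product, C9 β) | CC1(C)CC=C[C@]2(COC(=O)c3cccc(OC)c32)[C@@H]1C(=O)OCc1ccccc1
F7 | step 2 | 11-methoxy-6,7-seco-ent-podocarpa-8,11,13-trien-7,20-olid-6-oic acid | CC1(C)CCC[C@]2(COC(=O)c3cccc(OC)c32)[C@@H]1C(=O)O
F0 | step 5 | none | none
F8 | step 8 | 11β-hydroxy-6,7-seco-ent-podocarp-12-ene-6,19:7,20-diolide (C11 epimer of 11) | C[C@@]12CCC[C@]3(COC(=O)[C@@H]4CC=C[C@H](O)[C@H]43)[C@@H]1C(=O)OC2
F9 | step 8 | 11α-(4-nitrobenzoyloxy)-6,7-seco-ent-podocarp-12-ene-6,19:7,20-diolide | C[C@@]12CCC[C@]3(COC(=O)[C@@H]4CC=C[C@@H](OC(=O)c5ccc(cc5)[N+](=O)[O-])[C@H]43)[C@@H]1C(=O)OC2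
F10 | step 11 | 8-(2-bromoprop-2-enyl)-11α-hydroxy-6,7-seco-ent-podocarp-12-ene-6,19:7,20-diolide | C[C@@]12CCC[C@]3(COC(=O)[C@@]4(CC(Br)=C)CC=C[C@@H](O)[C@H]43)[C@@H]1C(=O)OC2
F11 | step 11 | 8-(2-bromoprop-2-enyl)-11-oxo-6,7-seco-ent-podocarp-12-ene-6,19:7,20-diolide | C[C@@]12CCC[C@]3(COC(=O)[C@@]4(CC(Br)=C)CC=CC(=O)[C@H]43)[C@@H]1C(=O)OC2
F12 | step 11 | 11-oxo-6,7-seco-ent-kaur-16-ene-6,19:7,20-diolide | C[C@@]12CCC[C@]3(COC(=O)[C@@]45C[C@@H](CC(=O)[C@H]43)C(=C)C5)[C@@H]1C(=O)OC2
F13 | step 11 | 11α-hydroxy-6,7-seco-ent-kaur-16-ene-6,19:7,20-diolide | C[C@@]12CCC[C@]3(COC(=O)[C@@]45C[C@@H](C[C@@H](O)[C@H]43)C(=C)C5)[C@@H]1C(=O)OC2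
F14 | step 14 | 15,17-dihydroxy-11α-(tert-butyldimethylsilyloxy)-6,7-seco-ent-kaurane-6,19:7,20-diolide (H-16 exo, C15 not defined) | C[C@@]12CCC[C@]3(COC(=O)[C@@]45C[C@@H](C[C@@H](O[Si](C)(C)C(C)(C)C)[C@H]43)[C@@H](CO)C5O)[C@@H]1C(=O)OC2
F15 | step 14 | 15-hydroxy-11α,17-bis(tert-butyldimethylsilyloxy)-6,7-seco-ent-kaurane-6,19:7,20-diolide | C[C@@]12CCC[C@]3(COC(=O)[C@@]45C[C@@H](C[C@@H](O[Si](C)(C)C(C)(C)C)[C@H]43)[C@@H](CO[Si](C)(C)C(C)(C)C)C5O)[C@@H]1C(=O)OC2
F16 | step 14 | 11α,17-bis(tert-butyldimethylsilyloxy)-15-oxo-6,7-seco-ent-kaurane-6,19:7,20-diolide | C[C@@]12CCC[C@]3(COC(=O)[C@@]45C[C@@H](C[C@@H](O[Si](C)(C)C(C)(C)C)[C@H]43)[C@@H](CO[Si](C)(C)C(C)(C)C)C5=O)[C@@H]1C(=O)OC2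
A1 | alternative 1 | triene ester: 6,19-lactone of ring A with C10 bearing CH2O–CO–C(=CH2)CH2C(Br)=CH2 and a (Z)-2-(tert-butyldimethylsilyloxy)buta-1,3-dienyl group | C[C@@]12CCC[C@@](COC(=O)C(=C)CC(Br)=C)(/C=C(/C=C)O[Si](C)(C)C(C)(C)C)[C@@H]1C(=O)OC2
A2 | alternative 1 | Diels–Alder adduct: 8-(2-bromoprop-2-enyl)-11-(tert-butyldimethylsilyloxy)-6,7-seco-ent-podocarp-11-ene-6,19:7,20-diolide | C[C@@]12CCC[C@]3(COC(=O)[C@@]4(CC(Br)=C)CCC=C(O[Si](C)(C)C(C)(C)C)[C@H]43)[C@@H]1C(=O)OC2
A3 | alternative 2 | 8-epi reductive-alkylation product: 8-(2-bromoprop-2-enyl)-11-methoxy-6,7-seco-ent-podocarpa-9(11),13-diene-6,19:7,20-diolide with the bromoallyl group syn to C1 | C[C@@]12CCC[C@]3(COC(=O)[C@]4(CC(Br)=C)C=CCC(OC)=C43)[C@@H]1C(=O)OC2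
A4 | alternative 3 | [(3aR,7aR)-3a-methyl-1-oxo-1,3,3a,4,5,7a-hexahydro-2-benzofuran-7-yl]methyl 1-(2-bromoprop-2-enyl)cyclohexa-2,5-diene-1-carboxylate | C[C@@]12CCC=C(COC(=O)C3(CC(Br)=C)C=CCC=C3)[C@@H]1C(=O)OC2
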